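## Retrosynthetic overview

1. Target 26 comes from alcohol 25 by a neutral oxidation, and 25 from silyl ether 24. The cyclohexadiene of 24 is the last ring formed, by thermal disrotatory 6π electrocyclization of the (E,Z,E,E)-tetraene 23 (new bond C1–C6, both ring stereocentres).
2. Tetraene 23 is cut at C4–C5 by Suzuki coupling into pyranone (Z)-dienyl iodide 13 and dienyl boronate 22.
3. Iodide 13 comes from a vinylogous aldol condensation of ethylpyranone 5 with (Z)-3-iodo-2-methylacrolein 9. The pyranone is the first ring formed, by triketide lactonisation.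
4. Boronate 22 comes from aldehyde 20 by Wittig and boron–Wittig olefination. Aldehyde 20 comes from (S)-Roche ester 14, the only source of chirality.
5. The alkene geometry fixes the relative configuration of the ring. The Roche-derived side-chain centre is the only bias on its absolute sense, and that bias is expected to be weak, so the two ring diastereomers are separated.

Assumption: (S)-Roche ester, 2-(triphenylphosphoranylidene)propanal, 1,1-bis(pinacolboryl)ethane and Me4NBH(OAc)3 are bought; C1–C10 number the polyene chain from the pyranone-bearing carbon.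

## Route

Step 1
Reactants: 1 ethyl 2-methyl-3-oxopentanoate (racemic)
Product: 3 ethyl 2,4-dimethyl-3,5-dioxoheptanoate, via dilithium dianion 2 (not isolated)
Conditions: LiN(i-Pr)2 (2.1 equiv), THF, −78 → 0 °C; EtC(O)N(OMe)Me, −78 → 0 °C; aq. NH4Cl
Reagents that add atoms: N-methoxy-N-methylpropanamide, CCC(=O)N(C)OC
Why: The γ-carbon of the β-keto ester dianion is acylated by the Weinreb amide (Claisen-type acylation, the chelated adduct stops over-reaction), and no lasting stereocentre is made.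

Step 2
Reactants: 3 ethyl 2,4-dimethyl-3,5-dioxoheptanoate
Product: 4 6-ethyl-4-hydroxy-3,5-dimethyl-2H-pyran-2-one
Conditions: DBU (1.5 equiv), PhMe, reflux; aq. HCl
Reagents that add atoms: none
Why: Base-mediated lactonisation of the enolised 5-keto group onto the ester (triketide cyclisation) forms the pyranone ring with loss of ethanol.

Step 3
Reactants: 4 6-ethyl-4-hydroxy-3,5-dimethyl-2H-pyran-2-one
Product: 5 2-ethyl-6-methoxy-3,5-dimethyl-4H-pyran-4-one
Conditions: MeOTf (1.2 equiv), CH2Cl2, rt; aq. NaHCO3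
Reagents that add atoms: methyl trifluoromethanesulfonate, COS(=O)(=O)C(F)(F)F
Why: Hard O-methylation at the lactone carbonyl oxygen (the 4-OH is flanked by two methyls) followed by proton loss gives the α-methoxy-γ-pyrone regioisomer.

Step 4
Reactants: 6 prop-2-yn-1-ol
Product: 8 (Z)-3-iodo-2-methylprop-2-en-1-ol, via vinylmagnesium alkoxide 7 (not isolated)
Conditions: MeMgBr (2.5 equiv), CuI (10 mol %), Et2O/THF, −10 °C → rt; I2, −78 → 0 °C; aq. NH4Cl
Reagents that add atoms: methylmagnesium bromide, C[Mg]Br; iodine, II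
Why: Alkoxide-directed, CuI-catalysed anti-carbomagnesiation (Duboudin reaction) places Mg cis to CH2O, and iodinolysis with retention gives the Z-iodide.

Step 5
Reactants: 8 (Z)-3-iodo-2-methylprop-2-en-1-ol
Product: 9 (Z)-3-iodo-2-methylprop-2-enal
Conditions: MnO2 (10 equiv), CH2Cl2, rt, dark; used at once
Reagents that add atoms: none
Why: Neutral allylic oxidation with MnO2 leaves the Z-iodoalkene geometry intact.

Step 6
Reactants: 5 2-ethyl-6-methoxy-3,5-dimethyl-4H-pyran-4-one; 9 (Z)-3-iodo-2-methylprop-2-enal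
Product: 13 2-[(2E,4Z)-5-iodo-4-methylpenta-2,4-dien-2-yl]-6-methoxy-3,5-dimethyl-4H-pyran-4-one, via lithium dienolate 10 (not isolated), via lithium aldolate 11 (not isolated), via allylic mesylate 12 (not isolated)
Conditions: LiN(SiMe3)2 (1.05 equiv), THF, −78 °C; 9, −78 °C; MsCl (1.2 equiv), −78 → 0 °C; DBU (3 equiv), 0 °C → rt, dark
Reagents that add atoms: none
Why: Vinylogous aldol addition of the γ-deprotonated pyranone, mesylation and E1cB elimination give the conjugated E-trisubstituted alkene (thermodynamic, pyranone anti to the chain) without touching the Z-vinyl iodide.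

Step 7
Reactants: 14 methyl (S)-3-hydroxy-2-methylpropanoate ((S)-Roche ester)
Product: 16 (S)-1-hydroxy-2-methylpentan-3-one, via Weinreb amide magnesium alkoxide 15 (not isolated)
Conditions: MeNH(OMe)·HCl (1.5 equiv), i-PrMgCl (4.5 equiv), THF, −20 °C; EtMgBr (3 equiv), 0 °C → rt; aq. NH4Cl
Reagents that add atoms: ethylmagnesium bromide, CC[Mg]Br
Why: In situ Weinreb amide formation and Grignard addition (Weinreb ketone synthesis) stop at the ketone through the chelated tetrahedral adduct, so the purchased stereocentre is never enolised.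

Step 8
Reactants: 16 (S)-1-hydroxy-2-methylpentan-3-one
Product: 17 (2S,3S)-2-methylpentane-1,3-diol
Conditions: Me4NBH(OAc)3 (4 equiv), MeCN/AcOH 1:1, −30 → −20 °C
Reagents that add atoms: none
Why: Hydroxyl-directed intramolecular hydride delivery (Evans–Saksena reduction) through a chair with the α-methyl equatorial should give mainly the 2,3-syn diol, and this new carbinol centre is temporary because it becomes the ketone in step 15.

Step 9
Reactants: 17 (2S,3S)-2-methylpentane-1,3-diol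
Product: 18 (2S,3S)-2-methyl-1,3-bis(triethylsilyloxy)pentane
Conditions: TESCl (2.5 equiv), imidazole (5 equiv), DMF, 0 °C → rt
Reagents that add atoms: chlorotriethylsilane, CC[Si](Cl)(CC)CC
Why: Routine silylation of both hydroxyls sets up the selective oxidation of the primary position.

Step 10
Reactants: 18 (2S,3S)-2-methyl-1,3-bis(triethylsilyloxy)pentane
Product: 20 (2R,3S)-2-methyl-3-(triethylsilyloxy)pentanal, via alkoxysulfonium chloride 19 (not isolated)
Conditions: (COCl)2 (4 equiv), DMSO (8 equiv), CH2Cl2, −78 → −40 °C; Et3N, −78 → 0 °C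
Reagents that add atoms: none
Why: Under Swern conditions the primary TES ether is cleaved and oxidised selectively while the hindered secondary TES ether survives (the descriptor at C2 changes only through CIP priorities).

Step 11
Reactants: 20 (2R,3S)-2-methyl-3-(triethylsilyloxy)pentanal
Product: 21 (2E,4S,5S)-2,4-dimethyl-5-(triethylsilyloxy)hept-2-enal
Conditions: Ph3P=C(Me)CHO (1.5 equiv), PhMe, 90 °C
Reagents that add atoms: 2-(triphenylphosphoranylidene)propanal, CC(C=O)=P(c1ccccc1)(c1ccccc1)c1ccccc1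
Why: Wittig olefination with the stabilised formyl ylide is E-selective and too weakly basic to epimerise the α-stereocentre.

Step 12
Reactants: 21 (2E,4S,5S)-2,4-dimethyl-5-(triethylsilyloxy)hept-2-enal
Product: 22 triethyl{[(3S,4S,5E,7Z)-4,6-dimethyl-8-(4,4,5,5-tetramethyl-1,3,2-dioxaborolan-2-yl)nona-5,7-dien-3-yl]oxy}silane (boron trans to the chain)
Conditions: MeCH(Bpin)2 (1.3 equiv), lithium 2,2,6,6-tetramethylpiperidide (1.3 equiv), THF, 0 °C; 21, −78 °C → rt; aq. NH4Cl
Reagents that add atoms: 1,1-bis(pinacolboryl)ethane, CC(B1OC(C)(C)C(C)(C)O1)B1OC(C)(C)C(C)(C)O1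
Why: Boron–Wittig olefination (1,2-addition of the α-boryl carbanion, then syn B–O elimination) is expected to place the remaining Bpin trans to the aldehyde-derived chain.

Step 13
Reactants: 13 2-[(2E,4Z)-5-iodo-4-methylpenta-2,4-dien-2-yl]-6-methoxy-3,5-dimethyl-4H-pyran-4-one; 22 triethyl{[(3S,4S,5E,7Z)-4,6-dimethyl-8-(4,4,5,5-tetramethyl-1,3,2-dioxaborolan-2-yl)nona-5,7-dien-3-yl]oxy}silane
Product: 24 2-methoxy-3,5-dimethyl-6-[(1S,6R)-1,3,5-trimethyl-6-[(2E,4S,5S)-4-methyl-5-(triethylsilyloxy)hept-2-en-2-yl]cyclohexa-2,4-dien-1-yl]-4H-pyran-4-one, via tetraene 23 (not isolated)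
Conditions: Pd(PPh3)4 (10 mol %), TlOEt (2 equiv), THF/H2O 3:1, rt, dark; short SiO2 plug; PhMe, 80 °C, dark
Reagents that add atoms: none
Why: Suzuki–Miyaura coupling with retention gives the (2E,4Z,6E,8E)-tetraene, whose thermal disrotatory 6π electrocyclization closes C1–C6 and puts the two outside groups (pyranone and side chain) cis, while the Roche-derived centre (A1,3-locked next to the side-chain alkene) biases the absolute sense only weakly, so 24 is expected with roughly an equal amount of its (1R,6S) ring diastereomer, which is removed by chromatography (HPLC if needed).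

Step 14
Reactants: 24 the cyclohexadiene TES ether
Product: 25 2-[(1S,6R)-6-[(2E,4S,5S)-5-hydroxy-4-methylhept-2-en-2-yl]-1,3,5-trimethylcyclohexa-2,4-dien-1-yl]-6-methoxy-3,5-dimethyl-4H-pyran-4-one
Conditions: HF·pyridine, pyridine, THF, 0 °C → rt
Reagents that add atoms: none
Why: Buffered fluoride desilylation frees the secondary alcohol without harming the methoxypyranone or the diene, and the alcohols give a second chance to separate the ring diastereomers.

Step 15
Reactants: 25 the secondary alcohol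
Product: 26 2-methoxy-3,5-dimethyl-6-[(1S,6R)-1,3,5-trimethyl-6-[(2E,4S)-4-methyl-5-oxohept-2-en-2-yl]cyclohexa-2,4-dien-1-yl]-4H-pyran-4-one (CNP0301958.3)
Conditions: Dess–Martin periodinane (1.5 equiv), NaHCO3, CH2Cl2, 0 °C → rt; rapid chromatography on neutral silica
Reagents that add atoms: none
Why: Buffered Dess–Martin oxidation is neutral, so the β,γ-unsaturated α-methyl ketone is formed without epimerisation or migration of the alkene into conjugation.

## Compound list

1 | ethyl 2-methyl-3-oxopentanoate (racemic) | CCOC(=O)C(C)C(=O)CC | starting material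
2 | dilithium dianion (bis-enolate) of 1 | CC=C(O[Li])C(C)=C(O[Li])OCC | intermediate
3 | ethyl 2,4-dimethyl-3,5-dioxoheptanoate (stereoisomer/tautomer mixture) | CCOC(=O)C(C)C(=O)C(C)C(=O)CC | intermediate
4 | 6-ethyl-4-hydroxy-3,5-dimethyl-2H-pyran-2-one | CCC1=C(C)C(O)=C(C)C(=O)O1 | intermediate
5 | 2-ethyl-6-methoxy-3,5-dimethyl-4H-pyran-4-one | CCc1oc(OC)c(C)c(=O)c1C | intermediate
6 | prop-2-yn-1-ol | C#CCO | starting material
7 | (Z)-3-(bromomagnesio)-2-methylprop-2-en-1-ol bromomagnesium alkoxide | Br[Mg]OC/C(C)=C\[Mg]Br | intermediate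
8 | (Z)-3-iodo-2-methylprop-2-en-1-ol | OC/C(C)=C\I | intermediate
9 | (Z)-3-iodo-2-methylprop-2-enal | O=C/C(C)=C\I | intermediate
10 | lithium dienolate of 5 (2-ethylidene-6-methoxy-3,5-dimethyl-2H-pyran-4-olate) | COC1=C(C)C(O[Li])=C(C)C(=CC)O1 | intermediate
11 | lithium aldolate, 2-[(4Z)-5-iodo-3-lithiooxy-4-methylpent-4-en-2-yl]-6-methoxy-3,5-dimethyl-4H-pyran-4-one (diastereomer mixture) | COc1oc(C(C)C(O[Li])/C(C)=C\I)c(C)c(=O)c1C | intermediate
12 | allylic mesylate of the aldol (diastereomer mixture) | COc1oc(C(C)C(OS(C)(=O)=O)/C(C)=C\I)c(C)c(=O)c1C | intermediate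
13 | 2-[(2E,4Z)-5-iodo-4-methylpenta-2,4-dien-2-yl]-6-methoxy-3,5-dimethyl-4H-pyran-4-one | COc1oc(/C(C)=C/C(C)=C\I)c(C)c(=O)c1C | intermediate
14 | methyl (S)-3-hydroxy-2-methylpropanoate | COC(=O)[C@@H](C)CO | starting material
15 | (S)-3-hydroxy-N-methoxy-N,2-dimethylpropanamide, chloromagnesium alkoxide | CON(C)C(=O)[C@@H](C)CO[Mg]Cl | intermediate
16 | (S)-1-hydroxy-2-methylpentan-3-one | CCC(=O)[C@@H](C)CO | intermediate
17 | (2S,3S)-2-methylpentane-1,3-diol | CC[C@H](O)[C@@H](C)CO | intermediate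
18 | (2S,3S)-2-methyl-1,3-bis(triethylsilyloxy)pentane | CC[C@H](O[Si](CC)(CC)CC)[C@@H](C)CO[Si](CC)(CC)CC | intermediate
19 | dimethyl[(2S,3S)-2-methyl-3-(triethylsilyloxy)pentyloxy]sulfonium chloride | CC[C@H](O[Si](CC)(CC)CC)[C@@H](C)CO[S+](C)C.[Cl-] | intermediate
20 | (2R,3S)-2-methyl-3-(triethylsilyloxy)pentanal | CC[C@H](O[Si](CC)(CC)CC)[C@@H](C)C=O | intermediate
21 | (2E,4S,5S)-2,4-dimethyl-5-(triethylsilyloxy)hept-2-enal | CC[C@H](O[Si](CC)(CC)CC)[C@@H](C)/C=C(\C)C=O | intermediate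
22 | triethyl{[(3S,4S,5E,7Z)-4,6-dimethyl-8-(4,4,5,5-tetramethyl-1,3,2-dioxaborolan-2-yl)nona-5,7-dien-3-yl]oxy}silane | CC[C@H](O[Si](CC)(CC)CC)[C@@H](C)/C=C(\C)/C=C(\C)B1OC(C)(C)C(C)(C)O1 | intermediate
23 | 2-methoxy-3,5-dimethyl-6-[(2E,4Z,6E,8E,10S,11S)-4,6,8,10-tetramethyl-11-(triethylsilyloxy)trideca-2,4,6,8-tetraen-2-yl]-4H-pyran-4-one | CC[C@H](O[Si](CC)(CC)CC)[C@@H](C)/C=C(\C)/C=C(\C)/C=C(C)\C=C(C)\c1oc(OC)c(C)c(=O)c1C | intermediate
24 | 2-methoxy-3,5-dimethyl-6-[(1S,6R)-1,3,5-trimethyl-6-[(2E,4S,5S)-4-methyl-5-(triethylsilyloxy)hept-2-en-2-yl]cyclohexa-2,4-dien-1-yl]-4H-pyran-4-one | CC[C@H](O[Si](CC)(CC)CC)[C@@H](C)/C=C(\C)[C@@H]1C(C)=CC(C)=C[C@]1(C)c1oc(OC)c(C)c(=O)c1C | intermediate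
25 | 2-[(1S,6R)-6-[(2E,4S,5S)-5-hydroxy-4-methylhept-2-en-2-yl]-1,3,5-trimethylcyclohexa-2,4-dien-1-yl]-6-methoxy-3,5-dimethyl-4H-pyran-4-one | CC[C@H](O)[C@@H](C)/C=C(\C)[C@@H]1C(C)=CC(C)=C[C@]1(C)c1oc(OC)c(C)c(=O)c1C | intermediate
26 | 2-methoxy-3,5-dimethyl-6-[(1S,6R)-1,3,5-trimethyl-6-[(2E,4S)-4-methyl-5-oxohept-2-en-2-yl]cyclohexa-2,4-dien-1-yl]-4H-pyran-4-one | CCC(=O)[C@@H](C)/C=C(\C)[C@@H]1C(C)=CC(C)=C[C@]1(C)c1oc(OC)c(C)c(=O)c1C | target

## Step count and risks

Total step count: 15. Longest linear sequence: 9 steps (steps 7 to 15, from 14).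

The three steps most likely to fail are steps 13, 12 and 6.

Step 13 joins two hindered trisubstituted partners, and the electrocyclization has little facial bias. If the Suzuki coupling stalls or scrambles the Z-alkene, the fallback sets out from 13 and 22 and reverses the polarity in a Stille coupling. Iodide 13 is stannylated (Me3SnSnMe3, Pd(PPh3)4, PhMe, 80 °C) to 2-methoxy-3,5-dimethyl-6-[(2E,4Z)-4-methyl-5-(trimethylstannyl)penta-2,4-dien-2-yl]-4H-pyran-4-one F1. Boronate 22 is iododeboronated with retention (N-iodosuccinimide, MeCN, 0 °C) to triethyl{[(3S,4S,5E,7E)-8-iodo-4,6-dimethylnona-5,7-dien-3-yl]oxy}silane F2. F1 and F2 are coupled (Pd(PPh3)4, CuI, CsF, DMF, rt) to tetraene 23, where the route is rejoined and heating gives 24. The diastereomer separation is unchanged and can be moved to alcohol 25.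

Step 12 depends on the geometry delivered by the boron–Wittig reaction. The fallback sets out from 21 and fixes the geometry by syn-hydrometallation. Corey–Fuchs olefination (CBr4, PPh3, CH2Cl2, 0 °C) gives triethyl{[(3S,4S,5E)-8,8-dibromo-4,6-dimethylocta-5,7-dien-3-yl]oxy}silane F3. Treatment with n-BuLi (2 equiv, THF, −78 °C) and then MeI gives triethyl{[(3S,4S,5E)-4,6-dimethylnon-5-en-7-yn-3-yl]oxy}silane F4. Hydrozirconation (Cp2Zr(H)Cl, THF, 50 °C, zirconium to the methyl-bearing carbon) gives chlorobis(cyclopentadienyl)[(2E,4E,6S,7S)-4,6-dimethyl-7-(triethylsilyloxy)nona-2,4-dien-2-yl]zirconium F5. Transmetallation with ZnCl2 gives [(2E,4E,6S,7S)-4,6-dimethyl-7-(triethylsilyloxy)nona-2,4-dien-2-yl]zinc chloride F6. Negishi coupling of F6 with 13 (Pd(PPh3)4, THF, rt) comes back to the route at tetraene 23.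

Step 6 is a one-pot vinylogous aldol and elimination on a labile Z-iodoenal. The fallback sets out from 9 and builds the pyranone last. Wittig reaction of 9 with Ph3P=C(Me)C(O)N(OMe)Me (CH2Cl2, rt) gives (2E,4Z)-5-iodo-N-methoxy-N,2,4-trimethylpenta-2,4-dienamide F7. Acylation of dianion 2 (made from 1 as in step 1) gives ethyl (6E,8Z)-9-iodo-2,4,6,8-tetramethyl-3,5-dioxonona-6,8-dienoate F8. DBU in warm PhMe closes it to 4-hydroxy-6-[(2E,4Z)-5-iodo-4-methylpenta-2,4-dien-2-yl]-3,5-dimethyl-2H-pyran-2-one F9. Methylation with MeOTf comes back to the route at 13.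

## Further compounds

F1 | step 13 | 2-methoxy-3,5-dimethyl-6-[(2E,4Z)-4-methyl-5-(trimethylstannyl)penta-2,4-dien-2-yl]-4H-pyran-4-one | COc1oc(/C(C)=C/C(C)=C\[Sn](C)(C)C)c(C)c(=O)c1C
F2 | step 13 | triethyl{[(3S,4S,5E,7E)-8-iodo-4,6-dimethylnona-5,7-dien-3-yl]oxy}silane | CC[C@H](O[Si](CC)(CC)CC)[C@@H](C)/C=C(\C)/C=C(\C)I
F3 | step 12 | triethyl{[(3S,4S,5E)-8,8-dibromo-4,6-dimethylocta-5,7-dien-3-yl]oxy}silane | CC[C@H](O[Si](CC)(CC)CC)[C@@H](C)/C=C(\C)C=C(Br)Br
F4 | step 12 | triethyl{[(3S,4S,5E)-4,6-dimethylnon-5-en-7-yn-3-yl]oxy}silane | CC[C@H](O[Si](CC)(CC)CC)[C@@H](C)/C=C(\C)C#CC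
F5 | step 12 | chlorobis(cyclopentadienyl)[(2E,4E,6S,7S)-4,6-dimethyl-7-(triethylsilyloxy)nona-2,4-dien-2-yl]zirconium | CC[C@H](O[Si](CC)(CC)CC)[C@@H](C)/C=C(\C)/C=C(\C)[Zr](Cl)(C1C=CC=C1)C1C=CC=C1
F6 | step 12 | [(2E,4E,6S,7S)-4,6-dimethyl-7-(triethylsilyloxy)nona-2,4-dien-2-yl]zinc chloride | CC[C@H](O[Si](CC)(CC)CC)[C@@H](C)/C=C(\C)/C=C(\C)[Zn]Cl
F7 | step 6 | (2E,4Z)-5-iodo-N-methoxy-N,2,4-trimethylpenta-2,4-dienamide | CON(C)C(=O)/C(C)=C/C(C)=C\I
F8 | step 6 | ethyl (6E,8Z)-9-iodo-2,4,6,8-tetramethyl-3,5-dioxonona-6,8-dienoate | CCOC(=O)C(C)C(=O)C(C)C(=O)/C(C)=C/C(C)=C\I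
F9 | step 6 | 4-hydroxy-6-[(2E,4Z)-5-iodo-4-methylpenta-2,4-dien-2-yl]-3,5-dimethyl-2H-pyran-2-one | O=C1OC(/C(C)=C/C(C)=C\I)=C(C)C(O)=C1C
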